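The vessel starts with free base and protonated nucleophile, and the electrophile runs in over 20 s. The reading to watch is the electrophile late in the run.

| flask | electrophile | free base | protonated nucleophile | remark | time |
|---|---|---|---|---|---|
| north | 0.27 M (fed, over 20 s) | 1 equiv | 1 equiv | run made earlier; the fed solution adds 0.10 times the starting volume |  |
| south | 0.20 M (fed, over 20 s) | 1 equiv | 1 equiv | run made earlier; the fed solution adds 0.10 times the starting volume |  |
| winter | 0.40 M (fed, over 20 s) | 1.00 equiv | 1.00 equiv | the fed solution adds 0.10 times the starting volume | 12 min |
| dusk | 0.40 M (fed, over 20 s) | 1.30 equiv | 1.00 equiv | the fed solution adds 0.10 times the starting volume | 12 min |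

| run | time / min | electrophile / % | target / % |
|---|---|---|---|
| north | 0.333 | 60.6 | 36.8 |
| north | 0.500 | 46.6 | 45.0 |
| north | 1.00 | 29.1 | 37.0 |
| north | 1.50 | 20.2 | 27.7 |
| north | 2.50 | 12.1 | 17.6 |
| north | 4.00 | 7.5 | 10.8 |
| south | 0.667 | 43.0 | 45.0 |
| south | 1.33 | 26.5 | 34.9 |
| south | 2.00 | 18.6 | 25.2 |
| south | 3.00 | 12.9 | 18.5 |
| south | 4.00 | 9.4 | 13.9 |

(readings scatter by 0.3 percentage points)

- charges are per starting volume, the dose included; the dosed solution carries all of it
- the analysis behind the earlier runs scatters by 0.3 percentage points, standard deviation

1. part of the electrophile that has reacted at the end, winter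
2. part of the electrophile that has reacted at the end, dusk
3. what raising the equivalents of free base from its lowest to its highest value here does to the part of the electrophile that has reacted (changes below 5 percentage points count as none) (it rises / no change / it falls)

I follow one molecule of electrophile. Its chance of being taken per minute is a rate constant times the concentration of its partner. If a partner charged one to one is used up in step, that chance falls as the electrophile falls. This is second-order decay with equal charges, and one over the share left then climbs in a straight line. The slope should grow with the charge, so I read it from 1.00 min to 4.00 min in north and from 1.33 min to 4.00 min in south: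

north: slope 3.30 min⁻¹, per charge 0.204 M⁻¹ s⁻¹

south: slope 2.57 min⁻¹, per charge 0.214 M⁻¹ s⁻¹

The slope rises with the charge. The mean per charge, 0.209 M⁻¹ s⁻¹, I call the pairing constant: the slope of that line divided by the charge. For winter I reckon:

share left = 1/(1 + pairing constant × charge × time) = 1.63 %

reacted = 98.4 %

Dusk adds free base. My winter reckoning leaves 1.63 %, smaller than the margin of 5 percentage points, so a rise in dusk past that margin does not fit it. The runs do not vary free base, so they show nothing about a fall, and my call of no change is a judgement.

The forecast gives 98.4 % (97.8 % to 98.9 %) for winter, 99.4 % (98 % to 100 %) for dusk, and no change, noting that “the slope scales with concentration”. It rests on the same kind of line as mine, so the agreement checks nothing.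

The flasks give 98.6 % for winter and 98.9 % for dusk, a change of 0.32 points: no change.

    nucleophile + acid set free ⇌ protonated nucleophile, settled at all times (K = 25.0 M⁻¹)
    electrophile + nucleophile → acid set free + target (k = 0.400 M⁻¹ s⁻¹)
    acid set free + target → side product (k = 0.390 M⁻¹ s⁻¹)
    acid set free + free base ⇌ salt of the base, settled at all times (K = 1.70 × 10⁵ M⁻¹)

At 12.0 min, winter holds nucleophile 0.00427 M beside electrophile 0.00504 M, so the partners are down together. Left ten times as long, the pairing constant gives 99.8 % reacted in winter; the flask gives 99.9 %.

A neighbour of winter has 0.600 equiv of protonated nucleophile. Counting one to one, I take the protonated nucleophile as the limiting reagent and reckon a surplus of 40.0 % of the electrophile. Against that surplus I reckon the partner's half-life as 0.346 min, far shorter than 12 min, so I expect 60.0 % reacted. The neighbour gives 60.0 %, with nucleophile 0 M and electrophile 40.0 % at the end.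

(All runs stem from a simulated flask from invented constants, noise included.)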